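**Retrosynthetic overview**
1. The target comes from double angeloylation of the trans-1,3-diol. The diol comes from a tricyclic bis-enone by Me2CuLi addition, β-borylation/oxidation and hydroxyl-directed reduction.
2. The cyclobutane is the last ring formed. Its bond between the two carbonyl α′-carbons is made by oxidative coupling of the bis-dienolate of a cis-fused 6-7 bis-enone.
3. Key step: the seven-membered ring comes from a one-carbon ring expansion of a cis-decalone. In a β-oxido carbenoid 1,2-shift, CH–CH3 is inserted between the C=O and the ring-fusion carbon.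
4. The cis-decalone comes from an enantioselective annulation of 4,4-dimethylcyclohexenone (isobutyraldehyde + methyl vinyl ketone) with a 2-silyloxybutadiene (from methyl vinyl ketone).
5. Ring order: cyclohexenone (ring B), then ring A, then ring B enlarged to seven members, then the cyclobutane.

Assumption: locants in the text are those of the name of the compound under discussion. TBS and TMS are counted as protecting groups. C9 of 11–13 and the carbinol carbon of 8 and 9 are left undefined in the SMILES, because these centres are planarised or destroyed later.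

**Step 1**
Reactants: 1 2-methylpropanal, 2 but-3-en-2-one
Product: 3 4,4-dimethylcyclohex-2-en-1-one
Conditions: cat. H2SO4, toluene, reflux (Dean–Stark)
Reagents that add atoms: none
Why: In this acid-catalysed Robinson annulation the enol of 1 adds to 2 (Michael addition) and the keto aldehyde closes by aldol condensation, only one enone being possible because the aldehyde α-carbon is quaternary, and no stereocenter is formed.

**Step 2**
Reactants: 2 but-3-en-2-one
Product: 4 tert-butyl(buta-1,3-dien-2-yloxy)dimethylsilane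
Conditions: TBSOTf, Et3N, Et2O, 0 °C
Reagents that add atoms: tert-butyldimethylsilyl trifluoromethanesulfonate CC(C)(C)[Si](C)(C)OS(=O)(=O)C(F)(F)F
Why: Soft enolisation and O-silylation of the methyl ketone (silyl enol ether formation) gives the 2-silyloxydiene, and no stereocenter is formed.

**Step 3**
Reactants: 3 4,4-dimethylcyclohex-2-en-1-one, 4 tert-butyl(buta-1,3-dien-2-yloxy)dimethylsilane
Product: 5 (4aR,8aS)-6-(tert-butyldimethylsilyloxy)-4,4-dimethyl-3,4,4a,5,8,8a-hexahydronaphthalen-1(2H)-one (cis-fused)
Conditions: (S)-3,3-diphenyl-1-(2-methylphenyl)tetrahydro-1H,3H-pyrrolo[1,2-c][1,3,2]oxazaborole (20 mol %), HNTf2 (20 mol %), CH2Cl2, −40 → 0 °C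
Reagents that add atoms: none
Why: In this Lewis-acid-catalysed Diels–Alder annulation the nucleophilic CH2 terminus of 4 bonds to the β-carbon of 3 ("para" rule), suprafacial addition fixes the cis ring fusion, and the chiral oxazaborolidinium cation (either antipode is available) shields one enantiotopic face of the bound enone so that C4a is set as R and C8a as S.

**Step 4**
Reactants: 5 (4aR,8aS)-6-(tert-butyldimethylsilyloxy)-4,4-dimethyl-3,4,4a,5,8,8a-hexahydronaphthalen-1(2H)-one, 6 1,1-dibromoethane
Product: 11 (4aR,9aS)-3-(tert-butyldimethylsilyloxy)-5,5,9-trimethyl-1,4,4a,5,6,7,9,9a-octahydro-8H-benzo[7]annulen-8-one (cis-fused; C9 epimers), via 1,1-dibromoethyllithium 7 (not isolated), via lithium alkoxide adduct 8 (not isolated), via beta-oxido carbenoid 9 (not isolated), via lithium enolate 10 (not isolated)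
Conditions: 6, LiN(iPr)2, THF/Et2O, −95 °C; then n-BuLi, −95 → 0 °C; H2O
Reagents that add atoms: none
Why: In this Nozaki–Yamamoto β-oxido carbenoid ring expansion 7 adds to the only carbonyl group, Br/Li exchange gives 9, and the more substituted ring-fusion carbon C8a undergoes the 1,2-shift to the electron-poor carbenoid carbon with loss of LiBr and retention at the migrating carbon, so the cis fusion survives, while the new C9 centre (set unselectively on protonation of 10) does not matter because it is planarised in step 6.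

**Step 5**
Reactants: 11 (4aR,9aS)-3-(tert-butyldimethylsilyloxy)-5,5,9-trimethyl-1,4,4a,5,6,7,9,9a-octahydro-8H-benzo[7]annulen-8-one
Product: 13 (4aR,9aS)-5,5,9-trimethyl-4a,5,9,9a-tetrahydro-3H-benzo[7]annulene-3,8(4H)-dione (cis-fused; C9 epimers), via bis(silyl enol ether) 12 (not isolated)
Conditions: LiN(iPr)2, TMSCl, THF, −78 °C; then Pd(OAc)2 (2.2 equiv), MeCN, rt
Reagents that add atoms: none
Why: Kinetic enolisation takes the less hindered C7 methylene, and a twofold Saegusa–Ito oxidation turns both silyl enol ethers into enones (each palladium enolate has only one neighbour bearing a β-hydrogen), which blocks C7 and C2 against enolisation in the next step without creating a stereocenter.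

**Step 6**
Reactants: 13 (4aR,9aS)-5,5,9-trimethyl-4a,5,9,9a-tetrahydro-3H-benzo[7]annulene-3,8(4H)-dione
Product: 15 (1R,2R,7S,8S)-2,6,6-trimethyltricyclo[5.4.0.0^2,8]undeca-4,9-diene-3,11-dione, via dilithium bis(dienolate) 14 (not isolated)
Conditions: LiN(iPr)2 (2.3 equiv), THF, −78 °C; then FeCl3 (2.3 equiv), DMF, −78 → −20 °C, 0.005 M
Reagents that add atoms: none
Why: Proposed new method: an intramolecular oxidative coupling of two different cross-conjugated lithium dienolates that closes a cyclobutane and an all-carbon quaternary centre in one operation - because both ketones are enones, kinetic deprotonation can only take the α′-hydrogens at C4 and C9, the cis ring fusion holds these two carbons gauche at about 3 Å, one-electron oxidation of the more electron-rich tetrasubstituted C9 dienolate by FeCl3 gives an α-keto radical that adds 4-exo to the C4 dienolate carbon, and the resulting ketyl radical anion is oxidised irreversibly by the second FeCl3 so that the strained ring cannot reopen, while the two tethers allow only the isomer with the seven-membered bridge on one face and the enone bridge on the other (C1 R, C2 R); the closest known reactions are the FeCl3 or CuCl2 oxidative dimerisation of kinetic enone enolates and the CuBr2- or iodine-mediated closure of adipate dianions to cyclobutane-1,2-diesters.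

**Step 7**
Reactants: 15 (1R,2R,7S,8S)-2,6,6-trimethyltricyclo[5.4.0.0^2,8]undeca-4,9-diene-3,11-dione
Product: 17 (1R,2R,7S,8S,9R)-2,6,6,9-tetramethyltricyclo[5.4.0.0^2,8]undec-4-ene-3,11-dione, via lithium enolate 16 (not isolated)
Conditions: MeLi (2.2 equiv), CuI (1.1 equiv), Et2O, 0 °C; then 15, −78 °C; H2O
Reagents that add atoms: methyllithium [Li]C
Why: In this Gilman conjugate addition the unhindered β-carbon C9 of the bicyclo[3.1.1]heptenone reacts much faster than the neopentyl β-carbon C5 of the cycloheptenone, and the cuprate approaches anti to the C2 methyl group that overhangs the other face (the apoverbenone to trans-verbanone precedent), which sets C9 as R.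

**Step 8**
Reactants: 17 (1R,2R,7S,8S,9R)-2,6,6,9-tetramethyltricyclo[5.4.0.0^2,8]undec-4-ene-3,11-dione
Product: 19 (1R,2R,5R,7S,8S,9R)-5-hydroxy-2,6,6,9-tetramethyltricyclo[5.4.0.0^2,8]undecane-3,11-dione, via beta-boryl ketone 18 (not isolated)
Conditions: CuCl (5 mol %), NaOt-Bu (5 mol %), (R)-1-[(S)-2-(diphenylphosphino)ferrocenyl]ethyldicyclohexylphosphine (5 mol %), B2pin2, MeOH, THF, rt; then 30% H2O2, pH 7 buffer, 0 °C
Reagents that add atoms: hydrogen peroxide OO
Why: This copper-catalysed asymmetric β-borylation of a cyclic enone runs under ligand control because the two enone faces are sterically almost equal, so the ligand antipode that delivers boron to the face turned toward C8 is used, and the stereoretentive C–B oxidation then fixes C5 as R.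

**Step 9**
Reactants: 19 (1R,2R,5R,7S,8S,9R)-5-hydroxy-2,6,6,9-tetramethyltricyclo[5.4.0.0^2,8]undecane-3,11-dione
Product: 20 (1R,2R,3R,5R,7S,8S,9R)-3,5-dihydroxy-2,6,6,9-tetramethyltricyclo[5.4.0.0^2,8]undecan-11-one
Conditions: Me4NBH(OAc)3, MeCN/AcOH, −30 °C
Reagents that add atoms: none
Why: In this Evans–Saksena reduction the C5 hydroxyl binds the boron hydride and delivers hydride to the same face of the C3 ketone, giving the trans (anti) 1,3-diol with C3 as R, while the C11 ketone has no directing hydroxyl nearby and is not touched by this mild hydride.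

**Step 10**
Reactants: 20 (1R,2R,3R,5R,7S,8S,9R)-3,5-dihydroxy-2,6,6,9-tetramethyltricyclo[5.4.0.0^2,8]undecan-11-one, 21 angelic acid ((Z)-2-methylbut-2-enoic acid)
Product: 23 (1R,2R,3R,5R,7S,8S,9R)-2,6,6,9-tetramethyl-11-oxotricyclo[5.4.0.0^2,8]undecane-3,5-diyl bis[(Z)-2-methylbut-2-enoate] (target), via angelic trichlorobenzoic anhydride 22 (not isolated)
Conditions: 21 (3 equiv), 2,4,6-trichlorobenzoyl chloride, Et3N, toluene, rt; then 20, 80 °C
Reagents that add atoms: none
Why: Yamaguchi-type acylation through the mixed anhydride, run without a nucleophilic amine catalyst, esterifies hindered secondary alcohols and is known to preserve the Z geometry of angelates, and no stereocenter is touched.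

**Compound list**
1 | 2-methylpropanal | CC(C)C=O | starting material
2 | but-3-en-2-one | CC(=O)C=C | starting material
3 | 4,4-dimethylcyclohex-2-en-1-one | CC1(C)CCC(=O)C=C1 | intermediate
4 | tert-butyl(buta-1,3-dien-2-yloxy)dimethylsilane | C=CC(=C)O[Si](C)(C)C(C)(C)C | intermediate
5 | (4aR,8aS)-6-(tert-butyldimethylsilyloxy)-4,4-dimethyl-3,4,4a,5,8,8a-hexahydronaphthalen-1(2H)-one | C1CC(=O)[C@H]2CC=C(O[Si](C)(C)C(C)(C)C)C[C@H]2C1(C)C | intermediate
6 | 1,1-dibromoethane | CC(Br)Br | starting material
7 | 1,1-dibromoethyllithium | CC(Br)(Br)[Li] | intermediate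
8 | lithium alkoxide from addition of 7 to C1 of 5 | C1CC(O[Li])(C(C)(Br)Br)[C@H]2CC=C(O[Si](C)(C)C(C)(C)C)C[C@H]2C1(C)C | intermediate
9 | β-oxido carbenoid (1-bromo-1-lithioethyl alkoxide) | C1CC(O[Li])(C(C)(Br)[Li])[C@H]2CC=C(O[Si](C)(C)C(C)(C)C)C[C@H]2C1(C)C | intermediate
10 | lithium C8=C9 enolate of 11 | C1CC(O[Li])=C(C)[C@H]2CC=C(O[Si](C)(C)C(C)(C)C)C[C@H]2C1(C)C | intermediate
11 | (4aR,9aS)-3-(tert-butyldimethylsilyloxy)-5,5,9-trimethyl-1,4,4a,5,6,7,9,9a-octahydro-8H-benzo[7]annulen-8-one | C1CC(=O)C(C)[C@H]2CC=C(O[Si](C)(C)C(C)(C)C)C[C@H]2C1(C)C | intermediate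
12 | (4aR,9aS)-3-(tert-butyldimethylsilyloxy)-5,5,9-trimethyl-8-(trimethylsilyloxy)-4,4a,5,6,9,9a-hexahydro-1H-benzo[7]annulene | C1C=C(O[Si](C)(C)C)C(C)[C@H]2CC=C(O[Si](C)(C)C(C)(C)C)C[C@H]2C1(C)C | intermediate
13 | (4aR,9aS)-5,5,9-trimethyl-4a,5,9,9a-tetrahydro-3H-benzo[7]annulene-3,8(4H)-dione | C1=CC(=O)C(C)[C@H]2C=CC(=O)C[C@H]2C1(C)C | intermediate
14 | dilithium bis(dienolate) of 13 (C3=C4 and C8=C9) | C1=CC(O[Li])=C(C)[C@H]2C=CC(O[Li])=C[C@H]2C1(C)C | intermediate
15 | (1R,2R,7S,8S)-2,6,6-trimethyltricyclo[5.4.0.0^2,8]undeca-4,9-diene-3,11-dione | C1=CC(=O)[C@]2(C)[C@@H]3[C@@H]([C@H]2C(=O)C=C3)C1(C)C | intermediate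
16 | lithium C10=C11 enolate of 17 | C1=CC(=O)[C@]2(C)[C@@H]3[C@@H]([C@H]2C(O[Li])=C[C@H]3C)C1(C)C | intermediate
17 | (1R,2R,7S,8S,9R)-2,6,6,9-tetramethyltricyclo[5.4.0.0^2,8]undec-4-ene-3,11-dione | C1=CC(=O)[C@]2(C)[C@@H]3[C@@H]([C@H]2C(=O)C[C@H]3C)C1(C)C | intermediate
18 | (1R,2R,5R,7S,8S,9R)-2,6,6,9-tetramethyl-5-(4,4,5,5-tetramethyl-1,3,2-dioxaborolan-2-yl)tricyclo[5.4.0.0^2,8]undecane-3,11-dione | CC1(C)OB(OC1(C)C)[C@@H]2CC(=O)[C@]3(C)[C@@H]4[C@@H]([C@H]3C(=O)C[C@H]4C)C2(C)C | intermediate
19 | (1R,2R,5R,7S,8S,9R)-5-hydroxy-2,6,6,9-tetramethyltricyclo[5.4.0.0^2,8]undecane-3,11-dione | O[C@@H]1CC(=O)[C@]2(C)[C@@H]3[C@@H]([C@H]2C(=O)C[C@H]3C)C1(C)C | intermediate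
20 | (1R,2R,3R,5R,7S,8S,9R)-3,5-dihydroxy-2,6,6,9-tetramethyltricyclo[5.4.0.0^2,8]undecan-11-one | O[C@@H]1C[C@@H](O)[C@]2(C)[C@@H]3[C@@H]([C@H]2C(=O)C[C@H]3C)C1(C)C | intermediate
21 | angelic acid, (Z)-2-methylbut-2-enoic acid | C/C=C(/C)C(=O)O | starting material
22 | (Z)-2-methylbut-2-enoic 2,4,6-trichlorobenzoic anhydride | C/C=C(/C)C(=O)OC(=O)c1c(Cl)cc(Cl)cc1Cl | intermediate
23 | (1R,2R,3R,5R,7S,8S,9R)-2,6,6,9-tetramethyl-11-oxotricyclo[5.4.0.0^2,8]undecane-3,5-diyl bis[(Z)-2-methylbut-2-enoate] | C/C=C(/C)C(=O)O[C@@H]1C[C@@H](OC(=O)/C(C)=C\C)[C@]2(C)[C@@H]3[C@@H]([C@H]2C(=O)C[C@H]3C)C1(C)C | target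

**Step count**
Total steps: 10. Longest linear sequence: 9 (steps 1 and 3–10; step 2 is a one-step side branch).

**The three steps most likely to fail**

Step 6 is the proposed new reaction. The strained four-membered ring may lose out to intermolecular coupling, chlorination or over-oxidation. The fallback uses known chemistry and runs from 13 back to 15.
- One equivalent of LiN(iPr)2 takes the more accessible C4 methylene, and TMSCl gives the cross-conjugated silyl dienol ether F1.
- NBS converts this into the (4R)-4-bromo bis-enone F2, with bromine entering anti to the seven-membered ring.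
- KOt-Bu in t-BuOH/THF generates the only possible C9 enolate. It displaces bromide in a 4-exo-tet intramolecular alkylation, the classical two-electron enolate-alkylation closure of bridged cyclobutanes, and gives 15.

Step 3 may suffer because the gem-dimethyl group next to the β-carbon makes 3 a sluggish dienophile. Turnover and enantioselectivity of the chiral catalyst could both be poor. The fallback runs from 3 and 4 back to 5.
- EtAlCl2-promoted cycloaddition gives the racemic cis cycloadduct F3.
- Lithiated (S)-N,S-dimethyl-S-phenylsulfoximine adds to the ketone to give diastereomeric carbinols that are separable by chromatography.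
- The (4aR,8aS)-configured β-hydroxysulfoximine F4 is isolated and thermolysed in refluxing toluene to release enantiopure 5. This replaces asymmetric catalysis by a resolution.

Step 4 carries two risks. The bulky carbenoid precursor may enolise the hindered ketone, or the C2 methylene may migrate instead of C8a. The fallback runs from 5 back to 11.
- 1-(Methylselanyl)ethyllithium, made from 1,1-bis(methylselanyl)ethane and n-BuLi, is less basic and adds cleanly to give the β-hydroxyselenide F5.
- AgBF4 on alumina in CH2Cl2 triggers a cationic semipinacol ring expansion. For this reaction type, preferential migration of the more substituted carbon is well documented, and the product is 11.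

**Further compounds**
F1 | step 6 | (4aS,9aS)-5,5,9-trimethyl-3-(trimethylsilyloxy)-4a,5,9,9a-tetrahydro-8H-benzo[7]annulen-8-one (C3=C4 silyl dienol ether) | C1=CC(=O)C(C)[C@H]2C=CC(O[Si](C)(C)C)=C[C@H]2C1(C)C
F2 | step 6 | (4R,4aR,9aR)-4-bromo-5,5,9-trimethyl-4a,5,9,9a-tetrahydro-3H-benzo[7]annulene-3,8(4H)-dione | C1=CC(=O)C(C)[C@H]2C=CC(=O)[C@H](Br)[C@H]2C1(C)C
F3 | step 3 | racemic cis-6-(tert-butyldimethylsilyloxy)-4,4-dimethyl-3,4,4a,5,8,8a-hexahydronaphthalen-1(2H)-one | C1CC(=O)C2CC=C(O[Si](C)(C)C(C)(C)C)CC2C1(C)C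
F4 | step 3 | (4aR,8aS)-6-(tert-butyldimethylsilyloxy)-4,4-dimethyl-1-{[(S)-N-methyl-S-phenylsulfonimidoyl]methyl}-1,2,3,4,4a,5,8,8a-octahydronaphthalen-1-ol | C1CC(O)(C[S@@](=O)(=NC)c3ccccc3)[C@H]2CC=C(O[Si](C)(C)C(C)(C)C)C[C@H]2C1(C)C
F5 | step 4 | (4aR,8aS)-6-(tert-butyldimethylsilyloxy)-4,4-dimethyl-1-[1-(methylselanyl)ethyl]-1,2,3,4,4a,5,8,8a-octahydronaphthalen-1-ol | C1CC(O)(C(C)[Se]C)[C@H]2CC=C(O[Si](C)(C)C(C)(C)C)C[C@H]2C1(C)C
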